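Everything rests on cutting the ethano bridge at the bond between its CH2 and C2 of the phenol ring, the carbon ortho to the free hydroxyl. A ruthenium-catalysed dehydrative ortho-C–H alkylation joins unprotected 3,5-dimethoxy-4-methylphenol with 2-[(2S)-5,7-dimethoxyflavan-8-yl]ethanol in one operation, at the final oxidation level and with water as the only by-product. The step exploits the phenolic OH as a native directing group and the symmetry of that ring: C2 and C6 are equivalent and C4 carries the methyl group, so only one mono-alkylation product can form. The alcohol partner already holds the flavan, whose C2 stereocentre comes from asymmetric transfer hydrogenation and an inverting Mitsunobu ring closure.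

Key step: step 8

Remark: the only stereocentre is C2 of the chroman (flavan numbering O1, C2 … C8a) and it is (S); the ruthenium catalyst of step 8 is taken as pre-formed.

Step 1
Reactants: 1 2-hydroxy-4,6-dimethoxybenzaldehyde; 2 acetophenone
Product: 3 (E)-3-(2-hydroxy-4,6-dimethoxyphenyl)-1-phenylprop-2-en-1-one
Conditions: KOH (50% aq.), EtOH, rt to 50 °C; then AcOH to pH 6, 0 °C
Reagents that add atoms: none
Why: Claisen–Schmidt (crossed aldol) condensation of the acetophenone enolate with the non-enolisable aldehyde and E1cB dehydration should give the conjugated E-enone, the mild acidification avoiding closure to the flavylium salt.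

Step 2
Reactants: 3 (E)-3-(2-hydroxy-4,6-dimethoxyphenyl)-1-phenylprop-2-en-1-one
Product: 4 3-(2-hydroxy-4,6-dimethoxyphenyl)-1-phenylpropan-1-one
Conditions: H2 (1 atm), 5% Pd/C, Ph2S (cat.), EtOAc, rt
Reagents that add atoms: none
Why: Catalytic hydrogenation over sulfide-poisoned Pd/C should saturate the enone C=C and leave the aryl ketone untouched.

Step 3
Reactants: 4 3-(2-hydroxy-4,6-dimethoxyphenyl)-1-phenylpropan-1-one
Product: 5 (R)-2-(3-hydroxy-3-phenylpropyl)-3,5-dimethoxyphenol
Conditions: RuCl[(R,R)-TsDPEN](p-cymene) (1 mol%), HCO2H/Et3N (5:2), DMF, 40 °C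
Reagents that add atoms: none
Why: Noyori–Ikariya asymmetric transfer hydrogenation of the aryl alkyl ketone should set the stereocentre, the CH/π contact between the arene ligand and the phenyl group in the six-membered outer-sphere transition state making the (R,R)-catalyst give the (R)-carbinol as it does with acetophenone.

Step 4
Reactants: 5 (R)-2-(3-hydroxy-3-phenylpropyl)-3,5-dimethoxyphenol
Product: 6 (2S)-5,7-dimethoxy-2-phenylchromane
Conditions: PPh3, DIAD, THF, 0 °C to rt
Reagents that add atoms: none
Why: Intramolecular Mitsunobu etherification, in which the phenoxide displaces the benzylic oxyphosphonium by SN2 (6-exo-tet), should close the pyran ring with inversion and turn the (R)-carbinol into the (2S)-flavan.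

Step 5
Reactants: 6 (2S)-5,7-dimethoxy-2-phenylchromane
Product: 7 (2S)-8-bromo-5,7-dimethoxy-2-phenylchromane
Conditions: NBS (1.0 equiv), CH2Cl2, −20 to 0 °C, dark
Reagents that add atoms: N-bromosuccinimide O=C1CCC(=O)N1Br
Why: Electrophilic aromatic bromination should go to C8, ortho to the ring oxygen whose alkyl group is tied back, in preference to C6 between two freely rotating methoxy groups, as is usual for 5,7-dialkoxyflavans.

Step 6
Reactants: 7 (2S)-8-bromo-5,7-dimethoxy-2-phenylchromane
Product: 9 2-[(2S)-5,7-dimethoxy-2-phenylchroman-8-yl]ethan-1-ol, via aryllithium 8 (not isolated)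
Conditions: n-BuLi, THF, −78 °C; then oxirane (3 equiv), −78 to 0 °C; H2O
Reagents that add atoms: oxirane C1CO1
Why: Bromine–lithium exchange followed by SN2 opening of ethylene oxide by the aryllithium should install the two-carbon alcohol at C8 while the non-acidic C2 stereocentre stays untouched at low temperature.

Step 7
Reactants: 10 2,6-dimethoxytoluene
Product: 12 3,5-dimethoxy-4-methylphenol, via arylboronic pinacol ester 11 (not isolated)
Conditions: [Ir(OMe)(cod)]2 (1 mol%), dtbpy (2 mol%), B2pin2 (0.55 equiv), THF, 80 °C; then Oxone, acetone/H2O, rt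
Reagents that add atoms: Oxone (potassium peroxymonosulfate) [K+].[O-]S(=O)(=O)OO
Why: Sterically controlled iridium-catalysed C–H borylation should occur only at C4, the one ring C–H without an ortho substituent, and ipso-oxidation of the boronate then gives the phenol.

Step 8
Reactants: 9 2-[(2S)-5,7-dimethoxy-2-phenylchroman-8-yl]ethan-1-ol; 12 3,5-dimethoxy-4-methylphenol
Product: 13 2-{2-[(2S)-5,7-dimethoxy-2-phenylchroman-8-yl]ethyl}-3,5-dimethoxy-4-methylphenol
Conditions: [(C6H6)(PCy3)(CO)RuH]BF4 (5 mol%), cyclopentene (additive), toluene, 100 °C, sealed tube; 12 in excess (3 equiv)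
Reagents that add atoms: none
Why: The cationic Ru–H complex should bind phenol 12 through oxygen, metalate the adjacent C2–H, cleave the C–O bond of the coordinated primary alcohol 9 to a Ru–alkyl and reductively eliminate the aryl–CH2 bond, releasing water. The closest known reaction type is this ruthenium-catalysed dehydrative ortho-C–H alkylation of electron-rich phenols with primary alcohols, applied here to two larger partners. No ring is closed and no stereocentre is formed; C2 of the chroman is remote from the reacting centres and no Brønsted acid is present to ionise its benzylic C–O bond. The step needs site selectivity for the carbon ortho to the free OH, and the hydroxyl-directed metalation secures it: C4 is blocked by the methyl group, C2 and C6 are equivalent, and the equally electron-rich C6–H of the flavan has no directing hydroxyl. Mono- over dialkylation and C- over O-alkylation should follow from the excess of 12, the added bulk after the first alkylation and the carbon-selective metalation pathway.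

Compound list
1 | 2-hydroxy-4,6-dimethoxybenzaldehyde | COc1cc(O)c(C=O)c(OC)c1 | starting material
2 | acetophenone | CC(=O)c1ccccc1 | starting material
3 | (E)-3-(2-hydroxy-4,6-dimethoxyphenyl)-1-phenylprop-2-en-1-one | COc1cc(O)c(/C=C/C(=O)c2ccccc2)c(OC)c1 | intermediate
4 | 3-(2-hydroxy-4,6-dimethoxyphenyl)-1-phenylpropan-1-one | COc1cc(O)c(CCC(=O)c2ccccc2)c(OC)c1 | intermediate
5 | (R)-2-(3-hydroxy-3-phenylpropyl)-3,5-dimethoxyphenol | O[C@@H](c1ccccc1)CCc1c(O)cc(OC)cc1OC | intermediate
6 | (2S)-5,7-dimethoxy-2-phenylchromane | COc1cc(OC)c2c(c1)O[C@H](c1ccccc1)CC2 | intermediate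
7 | (2S)-8-bromo-5,7-dimethoxy-2-phenylchromane | COc1cc(OC)c2c(c1Br)O[C@H](c1ccccc1)CC2 | intermediate
8 | [(2S)-5,7-dimethoxy-2-phenylchroman-8-yl]lithium | COc1cc(OC)c2c(c1[Li])O[C@H](c1ccccc1)CC2 | intermediate (not isolated)
9 | 2-[(2S)-5,7-dimethoxy-2-phenylchroman-8-yl]ethan-1-ol | COc1cc(OC)c2c(c1CCO)O[C@H](c1ccccc1)CC2 | intermediate
10 | 2,6-dimethoxytoluene | COc1cccc(OC)c1C | starting material
11 | 2-(3,5-dimethoxy-4-methylphenyl)-4,4,5,5-tetramethyl-1,3,2-dioxaborolane | COc1cc(B2OC(C)(C)C(C)(C)O2)cc(OC)c1C | intermediate (not isolated)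
12 | 3,5-dimethoxy-4-methylphenol | COc1cc(O)cc(OC)c1C | intermediate
13 | 2-{2-[(2S)-5,7-dimethoxy-2-phenylchroman-8-yl]ethyl}-3,5-dimethoxy-4-methylphenol | COc1cc(O)c(CCc2c(OC)cc(OC)c3c2O[C@H](c2ccccc2)CC3)c(OC)c1C | target

Total step count: 8. Longest linear sequence: 7 (steps 1–6 and 8); step 7 supplies the second fragment.

Steps most likely to fail

Step 8 (key step). The catalyst may be deactivated by the chelating polyether partners, alcohol 9 may dehydrate to the styrene, or the benzylic C2–O bond may ionise at 100 °C, so that conversion stalls or the stereocentre erodes. The fallback makes the same bond by a Negishi sp3–sp2 coupling and sets out from 9 and 12. Appel iodination of 9 (I2, PPh3, imidazole, CH2Cl2) would give (2S)-8-(2-iodoethyl)-5,7-dimethoxy-2-phenylchromane F1. Phenol 12 would be O-benzylated (BnBr, K2CO3, DMF) to 1-(benzyloxy)-3,5-dimethoxy-4-methylbenzene F2 and brominated (NBS, MeCN, 0 °C) at one of its two equivalent free positions to 1-(benzyloxy)-2-bromo-3,5-dimethoxy-4-methylbenzene F3. Zinc insertion into F1 (Zn dust, LiCl, THF) would give the alkylzinc iodide F4, which is coupled with F3 (Pd(OAc)2, CPhos, THF, 60 °C) to the O-benzyl ether of the target F5. Hydrogenolysis (H2, Pd/C, EtOAc, rt) comes back to the route at 13.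

Step 5. Site selection between C8 and C6 may be poor, or a second bromination may compete. The fallback fixes the position through the phenol before ring closure and sets out from 5. Magnesium-mediated ortho-specific formylation (MgCl2, Et3N, paraformaldehyde, MeCN, reflux) can only reach the one free position ortho to OH and would give (R)-2-hydroxy-3-(3-hydroxy-3-phenylpropyl)-4,6-dimethoxybenzaldehyde F6. Mitsunobu closure (PPh3, DIAD, THF) would give (2S)-5,7-dimethoxy-2-phenylchromane-8-carbaldehyde F7, and Wittig methylenation (Ph3PCH3Br, KOtBu, THF) would give (2S)-5,7-dimethoxy-2-phenyl-8-vinylchromane F8. Hydroboration with 9-BBN to the B-alkyl borane F9 and oxidation (NaOH, H2O2) comes back to the route at 9, bypassing 6 and 7.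

Step 4. Partial ionisation of the activated benzylic alcohol (SN1 leakage) or elimination to the styrene may erode enantiopurity or yield. The fallback sets the stereocentre by hydrogenation instead of substitution and sets out from 4. Acid-catalysed cyclodehydration (p-TsOH, toluene, Dean–Stark) would give 5,7-dimethoxy-2-phenyl-4H-chromene F10. Iridium-catalysed asymmetric hydrogenation of its enol-ether double bond (Ir–phosphinooxazoline BArF catalyst, enantiomer chosen for the (S)-product, H2 50 bar, CH2Cl2) comes back to the route at 6.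

Further compounds
F1 | step 8 | (2S)-8-(2-iodoethyl)-5,7-dimethoxy-2-phenylchromane | COc1cc(OC)c2c(c1CCI)O[C@H](c1ccccc1)CC2
F2 | step 8 | 1-(benzyloxy)-3,5-dimethoxy-4-methylbenzene | COc1cc(OCc2ccccc2)cc(OC)c1C
F3 | step 8 | 1-(benzyloxy)-2-bromo-3,5-dimethoxy-4-methylbenzene | COc1cc(OCc2ccccc2)c(Br)c(OC)c1C
F4 | step 8 | {2-[(2S)-5,7-dimethoxy-2-phenylchroman-8-yl]ethyl}zinc iodide | COc1cc(OC)c2c(c1CC[Zn]I)O[C@H](c1ccccc1)CC2
F5 | step 8 | (2S)-8-{2-[6-(benzyloxy)-2,4-dimethoxy-3-methylphenyl]ethyl}-5,7-dimethoxy-2-phenylchromane | COc1cc(OCc2ccccc2)c(CCc2c(OC)cc(OC)c3c2O[C@H](c2ccccc2)CC3)c(OC)c1C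
F6 | step 5 | (R)-2-hydroxy-3-(3-hydroxy-3-phenylpropyl)-4,6-dimethoxybenzaldehyde | O[C@@H](c1ccccc1)CCc1c(O)c(C=O)c(OC)cc1OC
F7 | step 5 | (2S)-5,7-dimethoxy-2-phenylchromane-8-carbaldehyde | COc1cc(OC)c2c(c1C=O)O[C@H](c1ccccc1)CC2
F8 | step 5 | (2S)-5,7-dimethoxy-2-phenyl-8-vinylchromane | COc1cc(OC)c2c(c1C=C)O[C@H](c1ccccc1)CC2
F9 | step 5 | 9-{2-[(2S)-5,7-dimethoxy-2-phenylchroman-8-yl]ethyl}-9-borabicyclo[3.3.1]nonane | COc1cc(OC)c2c(c1CCB1C3CCCC1CCC3)O[C@H](c1ccccc1)CC2
F10 | step 4 | 5,7-dimethoxy-2-phenyl-4H-chromene | COc1cc(OC)c2c(c1)OC(c1ccccc1)=CC2
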